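**Plan**

- Retrosynthesis: the C12 acetate is cut back to a triethylsilyl ether, then the ring bond C8–C9 is cut (alkyne hydroacylation). This opens the cyclopentenone to an acyclic 2-bromo-enal whose C12 carries a C7≡C8 enyne arm. Further cuts are C6–C7 (Sonogashira), C10=C11 (bromo-olefination), C12–C8 (alkynylation of an α-keto ester) and C12–C13 (dithiane alkylation).
- Forward: the C11–C20 keto ester is built first, the alkyne is added at C12, C9–C10 is attached by olefination and C1–C6 by coupling. The only ring (C8–C12) is closed third from the end, followed by the silyl-to-acetyl switch at C12.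
- Enabling feature: the exocyclic C7=C8 alkene conjugated to the C9 ketone, with H on C7 cis to C9 (C6 trans to C9), is the syn adduct of a C9 formyl C–H across a C7≡C8 alkyne attached to C12. Ring atoms C8, C9, C10, C11 and C12 therefore close through the single bond C8–C9.
- Stereochemistry: C12 from a ligand-controlled Si-face alkynylation; 14Z from (Z)-oct-2-en-1-ol; 5E from hydrozirconation–iodination; formyl cis to C12 from a kinetically controlled bromo-olefination; 7E from the syn hydroacylation.
- Locants C1–C20 are prostanoid numbers (C1 = ester carbon, C8–C12 = ring carbons).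

Key step: step 15

Assumption: the amino alcohol ligand of step 4 is taken to be the enantiomer that delivers the alkynylzinc to the Si face of the C12 ketone; both antipodes are equally available.

**Route**

Step 1
Reactants: 1 (Z)-oct-2-en-1-ol
Product: 2 (2Z)-1-bromooct-2-ene
Conditions: CBr4, PPh3, CH2Cl2, 0 °C
Reagents that add atoms: carbon tetrabromide, BrC(Br)(Br)Br
Why: Appel bromination of a primary allylic alcohol proceeds by SN2 displacement of the oxyphosphonium group at 0 °C, which should keep the Z alkene and avoid allylic transposition.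

Step 2
Reactants: 3 ethyl 1,3-dithiane-2-carboxylate; 2 (2Z)-1-bromooct-2-ene
Product: 5 ethyl 2-[(2Z)-oct-2-en-1-yl]-1,3-dithiane-2-carboxylate, via sodium dithiane carbanion 4 (not isolated)
Conditions: NaH, DMF/THF, 0 °C; then 2, 0 to 25 °C
Reagents that add atoms: none
Why: Alkylation of the soft, doubly stabilised dithiane ester carbanion (Corey–Seebach-type acyl anion equivalent) should occur by direct SN2 attack at the primary allylic carbon, so the Z alkene is carried over unchanged.

Step 3
Reactants: 5 ethyl 2-[(2Z)-oct-2-en-1-yl]-1,3-dithiane-2-carboxylate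
Product: 6 ethyl (4Z)-2-oxodec-4-enoate
Conditions: PhI(OCOCF3)2, MeCN/H2O (9:1), 0 °C, short contact; used at once
Reagents that add atoms: water, O
Why: Oxidative dithioacetal hydrolysis with a hypervalent iodine reagent attacks sulfur much faster than an isolated alkene and should release the α-keto ester under mild, brief conditions that limit migration of the skipped alkene.

Step 4
Reactants: 6 ethyl (4Z)-2-oxodec-4-enoate; 7 ethynyltrimethylsilane
Product: 8 ethyl (2S,4Z)-2-hydroxy-2-[(trimethylsilyl)ethynyl]dec-4-enoate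
Conditions: Zn(OTf)2 (20 mol%), threo-3-(tert-butyldimethylsilyloxy)-2-(dimethylamino)-1-(4-nitrophenyl)propan-1-ol (22 mol%; ligand antipode chosen for (2S)-8), Et3N (30 mol%), toluene, 50 °C
Reagents that add atoms: none
Why: In this zinc triflate–amine catalytic enantioselective alkynylation of an α-keto ester, the zinc acetylide bound to the chiral amino alkoxide should add to the Si face of the activated C12 ketone and set the tertiary carbinol as 2S (the same centre is 12R in the target, the descriptor changing only because C11 later becomes an alkene carbon).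

Step 5
Reactants: 8 ethyl (2S,4Z)-2-hydroxy-2-[(trimethylsilyl)ethynyl]dec-4-enoate
Product: 9 ethyl (2S,4Z)-2-(triethylsilyloxy)-2-[(trimethylsilyl)ethynyl]dec-4-enoate
Conditions: Et3SiOTf, 2,6-lutidine, CH2Cl2, −78 to 0 °C
Reagents that add atoms: triethylsilyl trifluoromethanesulfonate, CC[Si](CC)(CC)OS(=O)(=O)C(F)(F)F
Why: Silylation with a silyl triflate and a hindered pyridine base is the standard way to protect a tertiary alcohol and does not touch the ester, the alkynylsilane or the alkene.

Step 6
Reactants: 9 ethyl (2S,4Z)-2-(triethylsilyloxy)-2-[(trimethylsilyl)ethynyl]dec-4-enoate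
Product: 10 (2S,4Z)-2-(triethylsilyloxy)-2-[(trimethylsilyl)ethynyl]dec-4-enal
Conditions: i-Bu2AlH (1.1 equiv), CH2Cl2, −78 °C; MeOH, then aq. potassium sodium tartrate
Reagents that add atoms: none
Why: Low-temperature partial reduction of an α-silyloxy ester with i-Bu2AlH is a standard route to the aldehyde, and C12 bears no hydrogen, so the product cannot epimerise or enolise.

Step 7
Reactants: 11 methyl 2-[bis(2,2,2-trifluoroethoxy)phosphoryl]acetate
Product: 12 methyl 2,2-dibromo-2-[bis(2,2,2-trifluoroethoxy)phosphoryl]acetate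
Conditions: Br2, aq. NaOH, 0 °C
Reagents that add atoms: bromine, BrBr
Why: Exhaustive hypobromite bromination of the active methylene of a phosphonoacetate should give the gem-dibromide cleanly, avoiding the mixtures obtained on direct monobromination.

Step 8
Reactants: 12 methyl 2,2-dibromo-2-[bis(2,2,2-trifluoroethoxy)phosphoryl]acetate
Product: 13 methyl 2-bromo-2-[bis(2,2,2-trifluoroethoxy)phosphoryl]acetate
Conditions: SnCl2, EtOH/H2O, 0 °C
Reagents that add atoms: none
Why: Reductive removal of one bromine from an α,α-dibromo phosphonoacetate with SnCl2 is a known selective mono-dehalogenation that stops at the monobromide.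

Step 9
Reactants: 10 (2S,4Z)-2-(triethylsilyloxy)-2-[(trimethylsilyl)ethynyl]dec-4-enal; 13 methyl 2-bromo-2-[bis(2,2,2-trifluoroethoxy)phosphoryl]acetate
Product: 15 methyl (2E,4R,6Z)-2-bromo-4-(triethylsilyloxy)-4-[(trimethylsilyl)ethynyl]dodeca-2,6-dienoate, via potassium bromophosphonate carbanion 14 (not isolated)
Conditions: KOt-Bu, 18-crown-6, THF, −78 °C; then 10, −78 to −40 °C
Reagents that add atoms: none
Why: This Horner–Wadsworth–Emmons olefination in its Still–Gennari form (bis-trifluoroethyl phosphonate, dissociated potassium counter-ion, kinetic control) should place the ester cis to the aldehyde-derived C12 substituent, which with bromine on the α-carbon is the 2E isomer (ester cis, bromine trans to C12).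

Step 10
Reactants: 15 methyl (2E,4R,6Z)-2-bromo-4-(triethylsilyloxy)-4-[(trimethylsilyl)ethynyl]dodeca-2,6-dienoate
Product: 16 (2E,4R,6Z)-2-bromo-4-(triethylsilyloxy)-4-[(trimethylsilyl)ethynyl]dodeca-2,6-dien-1-ol
Conditions: i-Bu2AlH (2.5 equiv), CH2Cl2, −78 °C; aq. potassium sodium tartrate
Reagents that add atoms: none
Why: 1,2-Reduction of an α-bromo enoate to the 2-bromoallylic alcohol with i-Bu2AlH is well known and leaves the vinylic bromide, both silyl groups and the alkene geometry untouched at −78 °C.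

Step 11
Reactants: 16 (2E,4R,6Z)-2-bromo-4-(triethylsilyloxy)-4-[(trimethylsilyl)ethynyl]dodeca-2,6-dien-1-ol
Product: 17 (2E,4R,6Z)-2-bromo-4-ethynyl-4-(triethylsilyloxy)dodeca-2,6-dien-1-ol
Conditions: K2CO3 (0.2 equiv), MeOH, 0 °C
Reagents that add atoms: none
Why: Base-catalysed methanolysis of the alkynyl C–Si bond (protodesilylation) is far faster than cleavage or migration of the hindered tertiary triethylsilyl ether, so only the alkyne is unmasked.

Step 12
Reactants: 18 methyl hex-5-ynoate
Product: 20 methyl (5E)-6-iodohex-5-enoate, via alkenylzirconocene chloride 19 (not isolated)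
Conditions: Cp2Zr(H)Cl (1.1 equiv), THF, 25 °C; then I2, 0 °C
Reagents that add atoms: iodine, II
Why: Hydrozirconation adds Zr–H syn across the terminal alkyne with zirconium on the terminal carbon faster than it reduces the ester, and iodinolysis with retention should give the E iodide.

Step 13
Reactants: 17 (2E,4R,6Z)-2-bromo-4-ethynyl-4-(triethylsilyloxy)dodeca-2,6-dien-1-ol; 20 methyl (5E)-6-iodohex-5-enoate
Product: 21 methyl (5E,9R,11Z)-9-[(1E)-2-bromo-3-hydroxyprop-1-en-1-yl]-9-(triethylsilyloxy)heptadeca-5,11-dien-7-ynoate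
Conditions: Pd(PPh3)4 (5 mol%), CuI (10 mol%), Et3N, THF (degassed), 25 °C
Reagents that add atoms: none
Why: In this Sonogashira coupling, zerovalent palladium inserts into the unhindered alkenyl C–I bond at 25 °C much faster than into the hindered trisubstituted vinylic C–Br bond, so the C6–C7 bond should form with retention of the 5E geometry and the bromide is kept.

Step 14
Reactants: 21 methyl (5E,9R,11Z)-9-[(1E)-2-bromo-3-hydroxyprop-1-en-1-yl]-9-(triethylsilyloxy)heptadeca-5,11-dien-7-ynoate
Product: 22 methyl (5E,9R,11Z)-9-[(1E)-2-bromo-3-oxoprop-1-en-1-yl]-9-(triethylsilyloxy)heptadeca-5,11-dien-7-ynoate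
Conditions: Dess–Martin periodinane, NaHCO3, CH2Cl2, 0 °C; crude product used directly, kept cold and dark
Reagents that add atoms: none
Why: Buffered Dess–Martin oxidation of a primary allylic alcohol is neutral and fast, which should preserve the less stable enal geometry (formyl cis to C12; E by the sequence rules because bromine outranks the formyl carbon), and the silylated C12 oxygen cannot form a lactol.

Step 15
Reactants: 22 methyl (5E,9R,11Z)-9-[(1E)-2-bromo-3-oxoprop-1-en-1-yl]-9-(triethylsilyloxy)heptadeca-5,11-dien-7-ynoate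
Product: 23 methyl (5E,7E)-7-[(5R)-3-bromo-5-[(2Z)-oct-2-en-1-yl]-2-oxo-5-(triethylsilyloxy)cyclopent-3-en-1-ylidene]hept-5-enoate
Conditions: [Rh(dppe)]2(BF4)2 (5 mol%; dppe = 1,2-bis(diphenylphosphino)ethane), acetone (degassed), 25 °C, dark
Reagents that add atoms: none
Why: Proposed new method: cationic monovalent rhodium should insert into the formyl C–H bond of 22 to give an acyl hydride of trivalent rhodium held beside the C7≡C8 alkyne by the cis enal geometry, add hydride to C7 and rhodium to C8 in a syn fashion to form a six-membered rhodacycle, and release 23 by C8–C9 reductive elimination; this sequence is untested on a 2-bromo-2-enal with a fully substituted propargylic carbon. The closest known reaction type is the cationic rhodium–diphosphine hydroacylation of 5-alkynals to (E)-2-alkylidenecyclopentanones. The cyclopentenone closes in the 5-exo-dig mode, because syn delivery of acyl and hydride across the alkyne cannot place the resulting alkene inside a six-membered ring. No stereocentre is formed: C12 has no hydrogen and is not involved, the 7E geometry (C6 trans to C9) follows from the syn addition, and the 5E and 14Z alkenes are spectators, the latter too remote to compete. The step needs formyl C–H insertion to outrun vinylic C–Br insertion and decarbonylation, which the chelating diphosphine on cationic rhodium, the low temperature and the fast intramolecular capture by the adjacent alkyne should secure. The C12 oxygen is a silyl ether rather than an ester so that no propargylic acyloxy migration can occur.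

Step 16
Reactants: 23 methyl (5E,7E)-7-[(5R)-3-bromo-5-[(2Z)-oct-2-en-1-yl]-2-oxo-5-(triethylsilyloxy)cyclopent-3-en-1-ylidene]hept-5-enoate
Product: 24 methyl (5E,7E)-7-[(5R)-3-bromo-5-hydroxy-5-[(2Z)-oct-2-en-1-yl]-2-oxocyclopent-3-en-1-ylidene]hept-5-enoate
Conditions: HF·pyridine, pyridine, THF, 0 °C
Reagents that add atoms: none
Why: Fluoride-mediated cleavage of the tertiary triethylsilyl ether with buffered HF·pyridine is non-basic and weakly nucleophilic, so the cross-conjugated dienone, the vinylic bromide and the methyl ester should survive.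

Step 17
Reactants: 24 methyl (5E,7E)-7-[(5R)-3-bromo-5-hydroxy-5-[(2Z)-oct-2-en-1-yl]-2-oxocyclopent-3-en-1-ylidene]hept-5-enoate
Product: 25 methyl (5E,7E)-7-[(5R)-5-acetoxy-3-bromo-5-[(2Z)-oct-2-en-1-yl]-2-oxocyclopent-3-en-1-ylidene]hept-5-enoate (target)
Conditions: Ac2O, DMAP, CH2Cl2, 25 °C
Reagents that add atoms: acetic anhydride, CC(=O)OC(C)=O
Why: DMAP-catalysed acyl transfer (Steglich-type acetylation) is the usual way to esterify a tertiary alcohol, and since C12 carries no hydrogen the centre cannot epimerise.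

**Compound list**

1 | (Z)-oct-2-en-1-ol | CCCCC/C=C\CO | starting material
2 | (2Z)-1-bromooct-2-ene | CCCCC/C=C\CBr | intermediate
3 | ethyl 1,3-dithiane-2-carboxylate | CCOC(=O)C1SCCCS1 | starting material
4 | sodium 2-(ethoxycarbonyl)-1,3-dithian-2-ide | CCOC(=O)[C-]1SCCCS1.[Na+] | intermediate (not isolated)
5 | ethyl 2-[(2Z)-oct-2-en-1-yl]-1,3-dithiane-2-carboxylate | CCCCC/C=C\CC1(C(=O)OCC)SCCCS1 | intermediate
6 | ethyl (4Z)-2-oxodec-4-enoate | CCCCC/C=C\CC(=O)C(=O)OCC | intermediate
7 | ethynyltrimethylsilane | C#C[Si](C)(C)C | starting material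
8 | ethyl (2S,4Z)-2-hydroxy-2-[(trimethylsilyl)ethynyl]dec-4-enoate | CCCCC/C=C\C[C@](O)(C#C[Si](C)(C)C)C(=O)OCC | intermediate
9 | ethyl (2S,4Z)-2-(triethylsilyloxy)-2-[(trimethylsilyl)ethynyl]dec-4-enoate | CCCCC/C=C\C[C@](O[Si](CC)(CC)CC)(C#C[Si](C)(C)C)C(=O)OCC | intermediate
10 | (2S,4Z)-2-(triethylsilyloxy)-2-[(trimethylsilyl)ethynyl]dec-4-enal | CCCCC/C=C\C[C@](O[Si](CC)(CC)CC)(C#C[Si](C)(C)C)C=O | intermediate
11 | methyl 2-[bis(2,2,2-trifluoroethoxy)phosphoryl]acetate | COC(=O)CP(=O)(OCC(F)(F)F)OCC(F)(F)F | starting material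
12 | methyl 2,2-dibromo-2-[bis(2,2,2-trifluoroethoxy)phosphoryl]acetate | COC(=O)C(Br)(Br)P(=O)(OCC(F)(F)F)OCC(F)(F)F | intermediate
13 | methyl 2-bromo-2-[bis(2,2,2-trifluoroethoxy)phosphoryl]acetate | COC(=O)C(Br)P(=O)(OCC(F)(F)F)OCC(F)(F)F | intermediate
14 | potassium salt of the carbanion of 13 | COC(=O)[C-](Br)P(=O)(OCC(F)(F)F)OCC(F)(F)F.[K+] | intermediate (not isolated)
15 | methyl (2E,4R,6Z)-2-bromo-4-(triethylsilyloxy)-4-[(trimethylsilyl)ethynyl]dodeca-2,6-dienoate | CCCCC/C=C\C[C@](O[Si](CC)(CC)CC)(C#C[Si](C)(C)C)/C=C(Br)\C(=O)OC | intermediate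
16 | (2E,4R,6Z)-2-bromo-4-(triethylsilyloxy)-4-[(trimethylsilyl)ethynyl]dodeca-2,6-dien-1-ol | CCCCC/C=C\C[C@](O[Si](CC)(CC)CC)(C#C[Si](C)(C)C)/C=C(Br)\CO | intermediate
17 | (2E,4R,6Z)-2-bromo-4-ethynyl-4-(triethylsilyloxy)dodeca-2,6-dien-1-ol | CCCCC/C=C\C[C@](O[Si](CC)(CC)CC)(C#C)/C=C(Br)\CO | intermediate
18 | methyl hex-5-ynoate | COC(=O)CCCC#C | starting material
19 | methyl (5E)-6-[chlorobis(cyclopentadienyl)zirconio]hex-5-enoate | COC(=O)CCC/C=C/[Zr](Cl)(C1C=CC=C1)C1C=CC=C1 | intermediate (not isolated)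
20 | methyl (5E)-6-iodohex-5-enoate | COC(=O)CCC/C=C/I | intermediate
21 | methyl (5E,9R,11Z)-9-[(1E)-2-bromo-3-hydroxyprop-1-en-1-yl]-9-(triethylsilyloxy)heptadeca-5,11-dien-7-ynoate | CCCCC/C=C\C[C@](O[Si](CC)(CC)CC)(C#C/C=C/CCCC(=O)OC)/C=C(Br)\CO | intermediate
22 | methyl (5E,9R,11Z)-9-[(1E)-2-bromo-3-oxoprop-1-en-1-yl]-9-(triethylsilyloxy)heptadeca-5,11-dien-7-ynoate | CCCCC/C=C\C[C@](O[Si](CC)(CC)CC)(C#C/C=C/CCCC(=O)OC)/C=C(Br)\C=O | intermediate
23 | methyl (5E,7E)-7-[(5R)-3-bromo-5-[(2Z)-oct-2-en-1-yl]-2-oxo-5-(triethylsilyloxy)cyclopent-3-en-1-ylidene]hept-5-enoate | CCCCC/C=C\C[C@@]1(O[Si](CC)(CC)CC)C=C(Br)C(=O)/C1=C/C=C/CCCC(=O)OC | intermediate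
24 | methyl (5E,7E)-7-[(5R)-3-bromo-5-hydroxy-5-[(2Z)-oct-2-en-1-yl]-2-oxocyclopent-3-en-1-ylidene]hept-5-enoate | CCCCC/C=C\C[C@@]1(O)C=C(Br)C(=O)/C1=C/C=C/CCCC(=O)OC | intermediate
25 | methyl (5E,7E)-7-[(5R)-5-acetoxy-3-bromo-5-[(2Z)-oct-2-en-1-yl]-2-oxocyclopent-3-en-1-ylidene]hept-5-enoate | CCCCC/C=C\C[C@@]1(OC(C)=O)C=C(Br)C(=O)/C1=C/C=C/CCCC(=O)OC | target

**Step count**

Total step count: 17.
Longest linear sequence: 14 steps (steps 1–6, 9–11, 13–17, from (Z)-oct-2-en-1-ol).

**Steps most likely to fail**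

Step 15. The acyl rhodium hydride may lose CO (decarbonylation), rhodium may insert into the vinylic C–Br bond, or the enal may isomerise so that the formyl group no longer sits next to the alkyne before C–H activation occurs. The fallback uses known chemistry, sets out from 22 and returns at 23, and closes the same C8–C9 bond reductively instead of redox-neutrally. Hydrogen-mediated reductive cyclisation of the alkynal under cationic rhodium ([Rh(cod)2]OTf, 2,2'-bis(diphenylphosphino)biphenyl, catalytic 2-naphthoic acid, H2 at 1 atm, 1,2-dichloroethane, 25–40 °C) couples alkyne and aldehyde oxidatively without ever forming an acyl hydride. Hydrogenolysis then places hydrogen on C7 cis to C9, giving methyl (5E,7Z)-7-[(5R)-3-bromo-2-hydroxy-5-[(2Z)-oct-2-en-1-yl]-5-(triethylsilyloxy)cyclopent-3-en-1-ylidene]hept-5-enoate F1 as a mixture of C9 epimers; its exocyclic alkene has the same spatial arrangement as in 23, the descriptor changing only with the substituent ranking. Oxidation of the bis-allylic alcohol with Dess–Martin periodinane and NaHCO3 in CH2Cl2 at 0 °C then gives 23. This fallback removes the decarbonylation pathway but not the C–Br insertion risk.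

Step 4. Under amine and zinc Lewis acid at 50 °C the keto ester may enolise and the skipped C14=C15 alkene may move into conjugation, and facial discrimination may be modest for a purely aliphatic keto ester. The fallback replaces catalyst control by auxiliary control at low temperature; it sets out from 5 and returns at 10.
- Saponification (LiOH, THF/MeOH/H2O, 50 °C) gives 2-[(2Z)-oct-2-en-1-yl]-1,3-dithiane-2-carboxylic acid F2.
- Esterification with (1R,2S,5R)-5-methyl-2-(2-phenylpropan-2-yl)cyclohexan-1-ol (DCC, DMAP, CH2Cl2) gives (1R,2S,5R)-5-methyl-2-(2-phenylpropan-2-yl)cyclohexyl 2-[(2Z)-oct-2-en-1-yl]-1,3-dithiane-2-carboxylate F3.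
- Unmasking as in step 3 gives (1R,2S,5R)-5-methyl-2-(2-phenylpropan-2-yl)cyclohexyl (4Z)-2-oxodec-4-enoate F4.
- Addition of the bromomagnesium acetylide of 7 (from 7 and EtMgBr, THF, −78 °C) should occur on the keto face not shielded by the phenyl group. By analogy with additions to the glyoxylate of this auxiliary this is taken to be the Si face (the antipodal auxiliary is used otherwise), giving the 8-phenylmenthyl (2S,4Z)-2-hydroxy-2-[(trimethylsilyl)ethynyl]dec-4-enoate F5 without amine or heat.
- Silylation as in step 5 gives the 8-phenylmenthyl (2S,4Z)-2-(triethylsilyloxy)-2-[(trimethylsilyl)ethynyl]dec-4-enoate F6.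
- Reduction with excess i-Bu2AlH (CH2Cl2, −78 to 0 °C) releases the auxiliary and gives (2S,4Z)-2-(triethylsilyloxy)-2-[(trimethylsilyl)ethynyl]dec-4-en-1-ol F7.
- Dess–Martin oxidation of F7 gives 10.

Step 9. Addition of the phosphonate carbanion to the neopentyl-type aldehyde may be slow and the kinetic preference may erode, giving the isomer with the ester trans to C12, which cannot cyclise later. The fallback sets the geometry by a syn addition to an alkyne instead of by olefination; it sets out from 10 and returns at 15.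
- Dibromo-olefination (CBr4, PPh3, Et3N, CH2Cl2, 0 °C; first stage of a Corey–Fuchs sequence) gives (3R,5Z)-1,1-dibromo-3-(triethylsilyloxy)-3-[(trimethylsilyl)ethynyl]undeca-1,5-diene F8.
- n-BuLi (2.1 equiv, THF, −78 °C) induces Br–Li exchange and Fritsch–Buttenberg–Wiechell rearrangement to [(3R,5Z)-3-(triethylsilyloxy)-3-[(trimethylsilyl)ethynyl]undec-5-en-1-yn-1-yl]lithium F9 (not isolated).
- Trapping with ClCO2Me gives methyl (4R,6Z)-4-(triethylsilyloxy)-4-[(trimethylsilyl)ethynyl]dodec-6-en-2-ynoate F10.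
- Palladium-catalysed hydrostannation (Pd(PPh3)4, Bu3SnH, THF, 0 °C) adds H to C11 and tin to C10 syn across the electron-poor alkyne, giving methyl (2E,4R,6Z)-4-(triethylsilyloxy)-2-(tributylstannyl)-4-[(trimethylsilyl)ethynyl]dodeca-2,6-dienoate F11 with the ester cis to C12.
- Bromodestannylation with N-bromosuccinimide (CH2Cl2, −78 to 0 °C) proceeds with retention and gives 15.

**Further compounds**

F1 | step 15 | methyl (5E,7Z)-7-[(5R)-3-bromo-2-hydroxy-5-[(2Z)-oct-2-en-1-yl]-5-(triethylsilyloxy)cyclopent-3-en-1-ylidene]hept-5-enoate (C9 epimers) | CCCCC/C=C\C[C@@]1(O[Si](CC)(CC)CC)C=C(Br)C(O)/C1=C/C=C/CCCC(=O)OC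
F2 | step 4 | 2-[(2Z)-oct-2-en-1-yl]-1,3-dithiane-2-carboxylic acid | CCCCC/C=C\CC1(C(=O)O)SCCCS1
F3 | step 4 | (1R,2S,5R)-5-methyl-2-(2-phenylpropan-2-yl)cyclohexyl 2-[(2Z)-oct-2-en-1-yl]-1,3-dithiane-2-carboxylate | CCCCC/C=C\CC1(SCCCS1)C(=O)O[C@@H]2C[C@H](C)CC[C@H]2C(C)(C)c3ccccc3
F4 | step 4 | (1R,2S,5R)-5-methyl-2-(2-phenylpropan-2-yl)cyclohexyl (4Z)-2-oxodec-4-enoate | CCCCC/C=C\CC(=O)C(=O)O[C@@H]1C[C@H](C)CC[C@H]1C(C)(C)c2ccccc2
F5 | step 4 | (1R,2S,5R)-5-methyl-2-(2-phenylpropan-2-yl)cyclohexyl (2S,4Z)-2-hydroxy-2-[(trimethylsilyl)ethynyl]dec-4-enoate | CCCCC/C=C\C[C@](O)(C#C[Si](C)(C)C)C(=O)O[C@@H]1C[C@H](C)CC[C@H]1C(C)(C)c2ccccc2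
F6 | step 4 | (1R,2S,5R)-5-methyl-2-(2-phenylpropan-2-yl)cyclohexyl (2S,4Z)-2-(triethylsilyloxy)-2-[(trimethylsilyl)ethynyl]dec-4-enoate | CCCCC/C=C\C[C@](O[Si](CC)(CC)CC)(C#C[Si](C)(C)C)C(=O)O[C@@H]1C[C@H](C)CC[C@H]1C(C)(C)c2ccccc2
F7 | step 4 | (2S,4Z)-2-(triethylsilyloxy)-2-[(trimethylsilyl)ethynyl]dec-4-en-1-ol | CCCCC/C=C\C[C@](O[Si](CC)(CC)CC)(C#C[Si](C)(C)C)CO
F8 | step 9 | (3R,5Z)-1,1-dibromo-3-(triethylsilyloxy)-3-[(trimethylsilyl)ethynyl]undeca-1,5-diene | CCCCC/C=C\C[C@](O[Si](CC)(CC)CC)(C#C[Si](C)(C)C)C=C(Br)Br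
F9 | step 9 | [(3R,5Z)-3-(triethylsilyloxy)-3-[(trimethylsilyl)ethynyl]undec-5-en-1-yn-1-yl]lithium | CCCCC/C=C\C[C@](O[Si](CC)(CC)CC)(C#C[Si](C)(C)C)C#C[Li]
F10 | step 9 | methyl (4R,6Z)-4-(triethylsilyloxy)-4-[(trimethylsilyl)ethynyl]dodec-6-en-2-ynoate | CCCCC/C=C\C[C@](O[Si](CC)(CC)CC)(C#C[Si](C)(C)C)C#CC(=O)OC
F11 | step 9 | methyl (2E,4R,6Z)-4-(triethylsilyloxy)-2-(tributylstannyl)-4-[(trimethylsilyl)ethynyl]dodeca-2,6-dienoate | CCCCC/C=C\C[C@](O[Si](CC)(CC)CC)(C#C[Si](C)(C)C)/C=C([Sn](CCCC)(CCCC)CCCC)\C(=O)OC
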